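# Synthesis proposal for Mundulea flavanone B: Friedel–Crafts closure of ring C on a chiral 3-aryloxy-3-arylpropanoic acid

Flavanone numbering is used throughout: O1, C2, C3, C4, C4a, C5–C8, C8a; ring B positions are primed.

## The problem

Mundulea flavanone B (20) is a 2-arylchroman-4-one: a dihydropyranone ring C fused to a phloroglucinol-type ring A across C4a–C8a, with ring B on C2. Ring A is fully differentiated, with a free hydroxyl on C5, a methyl ether on C7 and a prenyl group on C8, so its three oxygens must be told apart by their positions relative to prenyl and carbonyl. C2 is the only stereocentre; no other centre can relay or repair it, so a reagent or catalyst must set it and every later step must keep it. C2 is fragile. As the benzylic carbon of a β-aryloxy ketone it opens to the chalcone under base, and through a quinone methide once the 4'-hydroxyl is free. Its C2–O1 bond can also ionise under acid when ring B is electron-rich. The prenyl alkene rules out hydrogenolysis, strong protic or Lewis acids and electrophilic oxidants, and the electron-rich ring A limits the oxidants further. Two features of the skeleton make the plan possible. Once O1 is tied to C2, C4a is the only unsubstituted ring A carbon ortho to O1 (C8 holds the prenyl group), and it is ortho or para to all three ring oxygens; an acyl electrophile on the O1–C2–C3 tether can therefore close ring C only there. After closure, C4=O lies peri to the 5-oxygen and marks it out from the 7-oxygen by chelation, so ring A can come from a symmetric precursor.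

## Retrosynthesis

**Unmasking (20 ⇒ 19 ⇒ 18).** The 4'-O–acetyl and 5-O–methyl bonds are cut last. The acetate of 19 is taken off under acid, because a free 4'-hydroxyflavanone racemises in base. The 5-methyl ether of 18 is cut before that, while ring B is still electron-poor. Carrying the 5-oxygen as a methyl ether, instead of as an ester, has three reasons:
- ring A can then come from a symmetric phenol, so the prenylation has no regiochemical choice;
- an aryl ester would not survive the aryloxide chemistry earlier in the route;
- the peri carbonyl of 18 allows the 5-methyl group to be removed without touching the 7-methyl group.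

The forward reactions must spare the prenyl alkene and C2.

**Ring C (18 ⇒ 16, through 17).** The C4–C4a bond is cut, which opens ring C to the acid 16. The neighbouring cuts are weaker. O1–C2 leads to a chalcone whose oxa-Michael closure is hard to make enantioselective. C2–C3 needs a carbenoid or an aldol onto a hindered ketone. The C4–C4a cut leaves an acyclic ether whose stereocentre is an ordinary sp3 carbon that can be set by catalysis. The forward reaction needs an acyl electrophile mild enough for the prenyl alkene; the three oxygens that activate C4a allow this. It also needs an electron-poor ring B so that C2–O1 does not ionise, hence the 4'-acetate in 16.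

**Functional group adjustment (16 ⇒ 14 ⇒ 12 ⇒ 10).** No skeletal bond is cut. The acetate of 16 is traced back to the silyl ether 14, the carboxyl group to the primary alcohol 12, and this to the vinyl group of 10. The acetate is introduced only at the acid stage, because the aryloxide of the etherification and the alkaline peroxide of the hydroboration would cleave or transfer an aryl ester. A triisopropylsilyl ether withstands both. The forward steps must tell the vinyl group from the prenyl alkene (9-BBN does) and must oxidise next to a β-aryloxy group without eliminating it.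

**The ether (10 ⇒ 4 + 8).** The O1–C2 bond is cut to the phenol 4 and the linear cinnamyl carbonate 8. This is the only stereogenic step. Iridium-catalysed allylic etherification is preferred to a Mitsunobu inversion because it starts from an achiral electrophile and gives the branched ether directly. A Mitsunobu reaction would need a separately made chiral benzylic alcohol. Both precursors are simple aromatic compounds. The forward reaction must give O-allylation at the branched position with high enantioselectivity from an ortho-substituted, electron-rich aryloxide.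

**The prenyl group (4 ⇒ 1 + 2).** The C8–CH2 bond is cut to 3,5-dimethoxyphenol (1) and prenyl bromide (2). Because 1 is symmetric, both ortho positions are the same, and the product has the prenyl group between the future O1 and the 7-methoxy group. The forward reaction must favour ortho C-alkylation over O-alkylation and para attack.

**The carbonate (8 ⇒ 7 ⇒ 6 ⇒ 5).** The carbonate C–O bond, the alcohol oxidation level and the silyl ether are traced back to commercial methyl 4-hydroxycinnamate (5). These are routine functional group changes with the (E)-alkene already in place.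

## Roads not taken

**Alternative 1:** The cut is C3–C4 together with O1–C2. The salicylaldehyde A2 would be turned by an orthoester and a chiral phosphoric acid into a methoxy ortho-quinone methide, which adds the styrene A3 in a [4+2] reaction to give the 2,4-cis-4-methoxyflavan A1.
- Merits: two bonds, ring C and the C2 stereocentre are formed in one convergent catalytic step, and the formyl group fixes the ring A regiochemistry.
- Weak points: A2 is a fully substituted benzaldehyde whose three oxygens and formyl group must be placed on the prenylated ring first. A1 is at the flavan-4-ol oxidation level, so the C4 methyl ether must be hydrolysed and oxidised, or oxidised directly at a benzylic position beside a prenyl group, before desilylation. A C4 stereocentre is made only to be destroyed. The electron-rich A3 is prone to acid-induced oligomerisation. Enantiocontrol in intermolecular cycloadditions of this kind with simple styrenes is less secure than in allylic etherification.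
- Comparison: this road joins the halves and closes the ring in one step, where the chosen plan needs five steps from the union to ring closure. Against that, the chosen plan sets a well-established asymmetric step, reaches the correct oxidation level directly, and needs no oxidation in the presence of the finished flavan.

**Alternative 2:** The cut is C8–C8a together with C4a–C5, so ring A is built last on a ring C that already holds C2. The bromopyranone A5 takes up the prenylated Brassard-type diene A6 across its C=C bond; loss of HBr and of a silyl methyl ether aromatises the adduct to A4.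
- Merits: ring A appears with the 5-hydroxyl free and the 7-methoxy group in place. No peri-demethylation, no acid-mediated acylation next to the prenyl group and only one protecting group are needed. In protecting-group economy and in the number of steps after the key step this road is better than the chosen plan.
- Weak points: A6 is a tetrasubstituted ketene acetal diene whose prenyl group sits on the terminus that must bond to C8a, which slows the addition. The double bond of A5 is a vinylogous ester and a poor dienophile, so a stepwise Michael pathway with uncertain regiochemistry is likely. The aromatisation releases HBr beside the prenyl alkene, and the β-alkoxy ketone of A5 can open by elimination, which would lose C2.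
- Comparison: the chosen plan is longer and pays with a protecting-group exchange and a demethylation. Against that, its ring-forming step is a classical reaction type with only one reachable site.

**Alternative 3:** The cut is C2–C3. The diazo ketone A8, an achiral benzyl ether, would be decomposed by Rh2(PTTL)4, used as whichever enantiomer delivers the (2S)-flavanone, to a carbenoid at C3 that inserts into the benzylic ether C–H bond and gives A7.
- Merits: the ring and the stereocentre arise in one catalytic step from an achiral precursor. If it worked, this would be the shortest route, and it is more step-economic than the chosen plan in the way it sets C2.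
- Weak points: the insertion is a 1,6-process, while such carbenoids prefer five-membered closures. The ether oxygen can attack the carbenoid to give an oxonium ylide, and a [1,2]-benzyl shift then leads to a benzofuranone. The prenyl alkene invites cyclopropanation. Enantiocontrol for acceptor-only carbenoids in six-membered insertions is not established.
- Comparison: chemoselectivity among several reactive sites rests on the catalyst alone. In the chosen plan the tether and the blocked C8 leave the electrophile one site, and the asymmetric step is separated from the ring closure.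

Key step: step 9

Assumption: the (Sa,Sc,Sc) antipode of the phosphoramidite ligand is taken as the one that gives the (S)-ether 10; if a first run shows the opposite sense, the mirror-image ligand is used and nothing else changes.

## Route

Step 1
Reactants: 1 3,5-dimethoxyphenol; 2 prenyl bromide (1-bromo-3-methylbut-2-ene)
Product: 4 3,5-dimethoxy-2-(3-methylbut-2-en-1-yl)phenol, via sodium 3,5-dimethoxyphenoxide 3 (not isolated)
Conditions: NaH, toluene, 0 °C; then 2, 0 °C to rt
Reagents that add atoms: sodium hydride, [Na+].[H-] (its sodium appears only in 3)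
Why: Ortho C-alkylation of a phenoxide: in toluene the sodium phenoxide reacts as a tight ion pair that delivers the allylic bromide to the ring carbon next to oxygen in preference to oxygen or the remote para carbon. The two ortho positions of 1 are equivalent, so one C-prenyl phenol results, with the prenyl group between the future O1 and the future 7-methoxy group.

Step 2
Reactants: 5 methyl (E)-3-(4-hydroxyphenyl)prop-2-enoate (methyl 4-hydroxycinnamate)
Product: 6 methyl (E)-3-[4-(triisopropylsilyloxy)phenyl]prop-2-enoate
Conditions: TIPSCl, imidazole, DMF, rt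
Reagents that add atoms: triisopropylsilyl chloride, CC(C)[Si](Cl)(C(C)C)C(C)C
Why: Standard silylation of a phenol. The triisopropylsilyl ether is chosen because it withstands the aryloxide and alkoxide bases of step 5 and the alkaline peroxide of step 6, which an aryl ester would not.

Step 3
Reactants: 6 methyl (E)-3-[4-(triisopropylsilyloxy)phenyl]prop-2-enoate
Product: 7 (E)-3-[4-(triisopropylsilyloxy)phenyl]prop-2-en-1-ol
Conditions: i-Bu2AlH, CH2Cl2, −78 °C; aq. potassium sodium tartrate
Reagents that add atoms: none
Why: 1,2-Reduction of an α,β-unsaturated ester to the allylic alcohol by i-Bu2AlH at low temperature; the alkene geometry and the silyl ether are untouched.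

Step 4
Reactants: 7 (E)-3-[4-(triisopropylsilyloxy)phenyl]prop-2-en-1-ol
Product: 8 methyl (E)-3-[4-(triisopropylsilyloxy)phenyl]prop-2-en-1-yl carbonate
Conditions: ClCO2Me, pyridine, CH2Cl2, 0 °C
Reagents that add atoms: methyl chloroformate, COC(=O)Cl
Why: Acylation of the primary allylic alcohol with a chloroformate gives the linear (E)-cinnamyl carbonate that the iridium catalyst needs as its allyl source.

Step 5
Reactants: 4 3,5-dimethoxy-2-(3-methylbut-2-en-1-yl)phenol; 8 methyl (E)-3-[4-(triisopropylsilyloxy)phenyl]prop-2-en-1-yl carbonate
Product: 10 {4-[(1S)-1-[3,5-dimethoxy-2-(3-methylbut-2-en-1-yl)phenoxy]prop-2-en-1-yl]phenoxy}triisopropylsilane, via lithium aryloxide 9 (not isolated)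
Conditions: 4 (excess), n-BuLi, THF, 0 °C; then 8, [Ir(cod)Cl]2 (2 mol%), (Sa,Sc,Sc)-O,O'-(1,1'-binaphthalene-2,2'-diyl) N,N-bis(1-phenylethyl)phosphoramidite (4 mol%), catalyst pre-activated with n-PrNH2, THF, rt
Reagents that add atoms: n-butyllithium, [Li]CCCC (its lithium appears only in 9)
Why: Iridium-catalysed asymmetric allylic etherification of a linear cinnamyl carbonate with an aryloxide: the cyclometalated iridium–phosphoramidite complex ionises 8 to an allyl complex, and the aryloxide attacks the aryl-bearing terminus from the face opposite the metal, which gives the branched ether. The new stereocentre (the future C2) is set by the chiral ligand, which fixes the face of the allyl unit bound to iridium; the prenyl alkene and the aryl silyl ether take no part.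

Step 6
Reactants: 10 {4-[(1S)-1-[3,5-dimethoxy-2-(3-methylbut-2-en-1-yl)phenoxy]prop-2-en-1-yl]phenoxy}triisopropylsilane
Product: 12 (3S)-3-[3,5-dimethoxy-2-(3-methylbut-2-en-1-yl)phenoxy]-3-[4-(triisopropylsilyloxy)phenyl]propan-1-ol, via B-alkyl-9-BBN adduct 11 (not isolated)
Conditions: 9-BBN, THF, 0 °C to rt; then aq. NaOH, H2O2, 0 °C
Reagents that add atoms: 9-BBN, B1C2CCCC1CCC2 (its boron and bicycle appear only in 11); hydrogen peroxide, OO
Why: Anti-Markovnikov hydroboration–oxidation: 9-BBN adds to the monosubstituted vinyl group far faster than to the trisubstituted prenyl alkene and places boron on the terminal carbon. Alkaline peroxide then replaces boron by hydroxyl with the stereocentre uninvolved.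

Step 7
Reactants: 12 (3S)-3-[3,5-dimethoxy-2-(3-methylbut-2-en-1-yl)phenoxy]-3-[4-(triisopropylsilyloxy)phenyl]propan-1-ol
Product: 14 (3S)-3-[3,5-dimethoxy-2-(3-methylbut-2-en-1-yl)phenoxy]-3-[4-(triisopropylsilyloxy)phenyl]propanoic acid, via aldehyde 13 (not isolated)
Conditions: TEMPO (cat.), PhI(OAc)2, MeCN/H2O (1:1), rt
Reagents that add atoms: water, O
Why: Nitroxyl-catalysed oxidation of a primary alcohol to the carboxylic acid in aqueous acetonitrile: aldehyde 13 is hydrated and oxidised further in the same flask. The near-neutral conditions avoid β-elimination of the aryloxy group and leave the alkene and the electron-rich arene alone.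

Step 8
Reactants: 14 (3S)-3-[3,5-dimethoxy-2-(3-methylbut-2-en-1-yl)phenoxy]-3-[4-(triisopropylsilyloxy)phenyl]propanoic acid
Product: 16 (3S)-3-(4-acetoxyphenyl)-3-[3,5-dimethoxy-2-(3-methylbut-2-en-1-yl)phenoxy]propanoic acid, via phenol acid 15 (not isolated)
Conditions: TBAF, AcOH, THF, 0 °C to rt; then Ac2O, pyridine, DMAP (cat.), 0 °C; aq. NaHCO3
Reagents that add atoms: acetic anhydride, CC(=O)OC(C)=O
Why: Buffered fluoride cleavage of the aryl silyl ether followed by O-acetylation in the same flask. Acetic acid keeps phenol 15 protonated so that it cannot expel the aryloxy group through a quinone methide, and the aqueous bicarbonate work-up returns the carboxyl group as the free acid. The exchange puts an electron-poor oxygen substituent on ring B before the acid-mediated ring closure.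

Step 9
Reactants: 16 (3S)-3-(4-acetoxyphenyl)-3-[3,5-dimethoxy-2-(3-methylbut-2-en-1-yl)phenoxy]propanoic acid
Product: 18 (2S)-4'-acetoxy-5,7-dimethoxy-8-(3-methylbut-2-en-1-yl)flavanone, via acyl trifluoroacetate 17 (not isolated)
Conditions: (CF3CO)2O, CH2Cl2 (dilute), 0 °C; cold aq. NaHCO3
Reagents that add atoms: trifluoroacetic anhydride, O=C(OC(=O)C(F)(F)F)C(F)(F)F (its trifluoroacetyl group appears only in 17)
Why: Trifluoroacetic anhydride turns the carboxyl group of 16 into the acyl trifluoroacetate 17; this mixed anhydride, polarised by the trifluoroacetic acid set free, acylates ring A at C4a through a Wheland intermediate that loses its proton to give the aryl ketone. The closest known reaction type is the intramolecular Friedel–Crafts acylation of 3-aryloxypropanoic acids to chroman-4-ones with trifluoroacetic anhydride or polyphosphoric acid. Ring C closes by a 6-exo-trig attack of the arene carbon on the activated acyl carbon, and the O1–C2–C3 tether allows no other ring size. No stereocentre is formed; C2 is not an enolisable centre, none of its bonds is touched, and it keeps the configuration set in step 5. Regioselectivity between C4a and C6 is fixed by the tether, which reaches only a position ortho to O1, and by the prenyl group that occupies C8. Chemoselectivity is needed against the prenyl alkene, the aryl acetate and the benzylic C2–O1 bond: C4a is activated by O1 and the 5-methoxy group (ortho) and by the 7-methoxy group (para), so closure should be complete at 0 °C with no acid stronger than the trifluoroacetic acid formed, and the acetoxy group on ring B withholds the electron push that would let C2–O1 ionise or let O1 be dealkylated by a protonated prenyl group.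

Step 10
Reactants: 18 (2S)-4'-acetoxy-5,7-dimethoxy-8-(3-methylbut-2-en-1-yl)flavanone
Product: 19 (2S)-4'-acetoxy-5-hydroxy-7-methoxy-8-(3-methylbut-2-en-1-yl)flavanone
Conditions: MgI2·OEt2, THF, 50 °C; aq. NH4Cl
Reagents that add atoms: none
Why: Chelation-controlled dealkylation of an aryl methyl ether peri to a carbonyl group: magnesium binds C4=O and the 5-methoxy oxygen and iodide removes that methyl group by SN2 attack, while the 7-methoxy group cannot chelate and stays. The magnesium iodide method is established for 5-methoxy-8-prenylflavanones and spares the prenyl alkene; keeping the 4'-oxygen acetylated denies ring C the quinone methide route to opening, so C2 should hold.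

Step 11
Reactants: 19 (2S)-4'-acetoxy-5-hydroxy-7-methoxy-8-(3-methylbut-2-en-1-yl)flavanone
Product: 20 Mundulea flavanone B, (2S)-5,4'-dihydroxy-7-methoxy-8-(3-methylbut-2-en-1-yl)flavanone
Conditions: HCl (1.25 M in MeOH), MeOH, 0 °C to rt
Reagents that add atoms: none
Why: Acid-catalysed transesterification of the aryl acetate with methanol. Acid is preferred to base because the free 4'-hydroxyflavanone opens ring C and racemises under basic conditions, and no hydroxyl group sits next to the prenyl group that could cyclise onto it.

## Compound list

1 | 3,5-dimethoxyphenol | COc1cc(O)cc(OC)c1 | starting material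
2 | prenyl bromide (1-bromo-3-methylbut-2-ene) | CC(C)=CCBr | starting material
3 | sodium 3,5-dimethoxyphenoxide | [Na+].[O-]c1cc(OC)cc(OC)c1 | intermediate (not isolated)
4 | 3,5-dimethoxy-2-(3-methylbut-2-en-1-yl)phenol | COc1cc(O)c(CC=C(C)C)c(OC)c1 | intermediate
5 | methyl (E)-3-(4-hydroxyphenyl)prop-2-enoate | COC(=O)/C=C/c1ccc(O)cc1 | starting material
6 | methyl (E)-3-[4-(triisopropylsilyloxy)phenyl]prop-2-enoate | COC(=O)/C=C/c1ccc(O[Si](C(C)C)(C(C)C)C(C)C)cc1 | intermediate
7 | (E)-3-[4-(triisopropylsilyloxy)phenyl]prop-2-en-1-ol | OC/C=C/c1ccc(O[Si](C(C)C)(C(C)C)C(C)C)cc1 | intermediate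
8 | methyl (E)-3-[4-(triisopropylsilyloxy)phenyl]prop-2-en-1-yl carbonate | COC(=O)OC/C=C/c1ccc(O[Si](C(C)C)(C(C)C)C(C)C)cc1 | intermediate
9 | lithium 3,5-dimethoxy-2-(3-methylbut-2-en-1-yl)phenoxide | [Li+].[O-]c1cc(OC)cc(OC)c1CC=C(C)C | intermediate (not isolated)
10 | {4-[(1S)-1-[3,5-dimethoxy-2-(3-methylbut-2-en-1-yl)phenoxy]prop-2-en-1-yl]phenoxy}triisopropylsilane | COc1cc(OC)c(CC=C(C)C)c(O[C@@H](C=C)c2ccc(O[Si](C(C)C)(C(C)C)C(C)C)cc2)c1 | intermediate
11 | 9-{(3S)-3-[3,5-dimethoxy-2-(3-methylbut-2-en-1-yl)phenoxy]-3-[4-(triisopropylsilyloxy)phenyl]propyl}-9-borabicyclo[3.3.1]nonane | COc1cc(OC)c(CC=C(C)C)c(O[C@@H](CCB2C3CCCC2CCC3)c2ccc(O[Si](C(C)C)(C(C)C)C(C)C)cc2)c1 | intermediate (not isolated)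
12 | (3S)-3-[3,5-dimethoxy-2-(3-methylbut-2-en-1-yl)phenoxy]-3-[4-(triisopropylsilyloxy)phenyl]propan-1-ol | COc1cc(OC)c(CC=C(C)C)c(O[C@@H](CCO)c2ccc(O[Si](C(C)C)(C(C)C)C(C)C)cc2)c1 | intermediate
13 | (3S)-3-[3,5-dimethoxy-2-(3-methylbut-2-en-1-yl)phenoxy]-3-[4-(triisopropylsilyloxy)phenyl]propanal | COc1cc(OC)c(CC=C(C)C)c(O[C@@H](CC=O)c2ccc(O[Si](C(C)C)(C(C)C)C(C)C)cc2)c1 | intermediate (not isolated)
14 | (3S)-3-[3,5-dimethoxy-2-(3-methylbut-2-en-1-yl)phenoxy]-3-[4-(triisopropylsilyloxy)phenyl]propanoic acid | COc1cc(OC)c(CC=C(C)C)c(O[C@@H](CC(=O)O)c2ccc(O[Si](C(C)C)(C(C)C)C(C)C)cc2)c1 | intermediate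
15 | (3S)-3-[3,5-dimethoxy-2-(3-methylbut-2-en-1-yl)phenoxy]-3-(4-hydroxyphenyl)propanoic acid | COc1cc(OC)c(CC=C(C)C)c(O[C@@H](CC(=O)O)c2ccc(O)cc2)c1 | intermediate (not isolated)
16 | (3S)-3-(4-acetoxyphenyl)-3-[3,5-dimethoxy-2-(3-methylbut-2-en-1-yl)phenoxy]propanoic acid | COc1cc(OC)c(CC=C(C)C)c(O[C@@H](CC(=O)O)c2ccc(OC(C)=O)cc2)c1 | intermediate
17 | (3S)-3-(4-acetoxyphenyl)-3-[3,5-dimethoxy-2-(3-methylbut-2-en-1-yl)phenoxy]propanoic trifluoroacetic anhydride | COc1cc(OC)c(CC=C(C)C)c(O[C@@H](CC(=O)OC(=O)C(F)(F)F)c2ccc(OC(C)=O)cc2)c1 | intermediate (not isolated)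
18 | (2S)-4'-acetoxy-5,7-dimethoxy-8-(3-methylbut-2-en-1-yl)flavanone | COc1cc(OC)c(CC=C(C)C)c2c1C(=O)C[C@@H](c1ccc(OC(C)=O)cc1)O2 | intermediate
19 | (2S)-4'-acetoxy-5-hydroxy-7-methoxy-8-(3-methylbut-2-en-1-yl)flavanone | COc1cc(O)c2c(c1CC=C(C)C)O[C@H](c1ccc(OC(C)=O)cc1)CC2=O | intermediate
20 | Mundulea flavanone B, (2S)-5,4'-dihydroxy-7-methoxy-8-(3-methylbut-2-en-1-yl)flavanone | COc1cc(O)c2c(c1CC=C(C)C)O[C@H](c1ccc(O)cc1)CC2=O | target

## Step count and risks

Total: 11 steps. Longest linear sequence: 10 steps (from 5 to 20, steps 2–11); the ring A branch from 1 is 8 steps.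

**Step 9 (key step).**
- Most likely failure: addition of the released trifluoroacetic acid to the prenyl alkene, or acid-induced loss of the aryloxy group from C2, before ring closure is complete. The same electron-rich ring that speeds the acylation also makes the ether oxygen a better partner for a protonated prenyl group.
- Fallback: this sets out from 16 and comes back at 18. The acid is converted under neutral conditions with 1-chloro-N,N,2-trimethylprop-1-en-1-amine into (3S)-3-(4-acetoxyphenyl)-3-[3,5-dimethoxy-2-(3-methylbut-2-en-1-yl)phenoxy]propanoyl chloride F8. This is closed with SnCl4 at −78 °C in the presence of 2,6-di-tert-butyl-4-methylpyridine, so that no free protic acid meets the alkene.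

**Step 5.**
- Most likely failure: competing C-allylation of the very electron-rich aryloxide, or attack at the unsubstituted allyl terminus. Re-ionisation of the doubly activated product ether by the catalyst could also erode the enantiomeric purity on long reaction times.
- Fallback: this sets out from ester 6 and phenol 4 and comes back at 12.
  - Copper-catalysed asymmetric conjugate borylation of 6 (CuCl, NaOt-Bu, a Josiphos-type ligand of the antipode that gives the R product, B2pin2, MeOH) gives methyl (3R)-3-(4,4,5,5-tetramethyl-1,3,2-dioxaborolan-2-yl)-3-[4-(triisopropylsilyloxy)phenyl]propanoate F3.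
  - NaBO3·4H2O oxidises it with retention to methyl (3R)-3-hydroxy-3-[4-(triisopropylsilyloxy)phenyl]propanoate F4.
  - LiBH4 reduces the ester to (1R)-1-[4-(triisopropylsilyloxy)phenyl]propane-1,3-diol F5.
  - TBSCl and imidazole silylate the primary hydroxyl to give (1R)-3-(tert-butyldimethylsilyloxy)-1-[4-(triisopropylsilyloxy)phenyl]propan-1-ol F6.
  - A Mitsunobu reaction with 4 (PPh3, DIAD, toluene, 0 °C) inverts the benzylic centre and gives tert-butyl{(3S)-3-[3,5-dimethoxy-2-(3-methylbut-2-en-1-yl)phenoxy]-3-[4-(triisopropylsilyloxy)phenyl]propoxy}dimethylsilane F7.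
  - HF·pyridine in THF/pyridine removes the primary silyl group and gives 12.

**Step 10.**
- Most likely failure: slow or incomplete ether cleavage at a temperature where ring C begins to open and close again, with erosion at C2, together with partial acetyl loss or transfer in the warm magnesium phenoxide.
- Fallback: this sets out from 18 and comes back at 20 with the order of the last two operations reversed. Methanolic HCl first removes the acetate to give (2S)-4'-hydroxy-5,7-dimethoxy-8-(3-methylbut-2-en-1-yl)flavanone F9. The 5-methyl ether is then cleaved through the boron chelate with BCl3 in CH2Cl2 at −78 °C, a temperature at which ring C cannot open.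

**Step 1.**
- Most likely failure: O-alkylation, attack at the para carbon between the two methoxy groups, and double alkylation, which would lower the supply of 4 and complicate its purification.
- Fallback: this sets out from 1 and comes back at 4 by O-alkylation and [3,3] rearrangement.
  - 3-Chloro-3-methylbut-1-yne with DBU and catalytic CuCl2 in MeCN at 0 °C gives 1,3-dimethoxy-5-[(2-methylbut-3-yn-2-yl)oxy]benzene F1.
  - Semihydrogenation (H2, Pd/CaCO3 poisoned with Pb(OAc)2, quinoline) gives 1,3-dimethoxy-5-[(2-methylbut-3-en-2-yl)oxy]benzene F2.
  - Heating in N,N-diethylaniline brings about the aromatic Claisen rearrangement to 4; the symmetry of the ring again leaves a single ortho product.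

## Further compounds

F1 | step 1 | 1,3-dimethoxy-5-[(2-methylbut-3-yn-2-yl)oxy]benzene | COc1cc(OC)cc(OC(C)(C)C#C)c1
F2 | step 1 | 1,3-dimethoxy-5-[(2-methylbut-3-en-2-yl)oxy]benzene | COc1cc(OC)cc(OC(C)(C)C=C)c1
F3 | step 5 | methyl (3R)-3-(4,4,5,5-tetramethyl-1,3,2-dioxaborolan-2-yl)-3-[4-(triisopropylsilyloxy)phenyl]propanoate | CC1(C)OB(OC1(C)C)[C@H](CC(=O)OC)c1ccc(O[Si](C(C)C)(C(C)C)C(C)C)cc1
F4 | step 5 | methyl (3R)-3-hydroxy-3-[4-(triisopropylsilyloxy)phenyl]propanoate | O[C@H](CC(=O)OC)c1ccc(O[Si](C(C)C)(C(C)C)C(C)C)cc1
F5 | step 5 | (1R)-1-[4-(triisopropylsilyloxy)phenyl]propane-1,3-diol | O[C@H](CCO)c1ccc(O[Si](C(C)C)(C(C)C)C(C)C)cc1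
F6 | step 5 | (1R)-3-(tert-butyldimethylsilyloxy)-1-[4-(triisopropylsilyloxy)phenyl]propan-1-ol | O[C@H](CCO[Si](C)(C)C(C)(C)C)c1ccc(O[Si](C(C)C)(C(C)C)C(C)C)cc1
F7 | step 5 | tert-butyl{(3S)-3-[3,5-dimethoxy-2-(3-methylbut-2-en-1-yl)phenoxy]-3-[4-(triisopropylsilyloxy)phenyl]propoxy}dimethylsilane | COc1cc(OC)c(CC=C(C)C)c(O[C@@H](CCO[Si](C)(C)C(C)(C)C)c2ccc(O[Si](C(C)C)(C(C)C)C(C)C)cc2)c1
F8 | step 9 | (3S)-3-(4-acetoxyphenyl)-3-[3,5-dimethoxy-2-(3-methylbut-2-en-1-yl)phenoxy]propanoyl chloride | COc1cc(OC)c(CC=C(C)C)c(O[C@@H](CC(Cl)=O)c2ccc(OC(C)=O)cc2)c1
F9 | step 10 | (2S)-4'-hydroxy-5,7-dimethoxy-8-(3-methylbut-2-en-1-yl)flavanone | COc1cc(OC)c(CC=C(C)C)c2c1C(=O)C[C@@H](c1ccc(O)cc1)O2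
A1 | alternative 1 | (2S)-2,4-cis-4,7-dimethoxy-8-(3-methylbut-2-en-1-yl)-5,4'-bis(triisopropylsilyloxy)flavan | COc1cc(O[Si](C(C)C)(C(C)C)C(C)C)c2c(c1CC=C(C)C)O[C@H](c1ccc(O[Si](C(C)C)(C(C)C)C(C)C)cc1)C[C@@H]2OC
A2 | alternative 1 | 2-hydroxy-4-methoxy-3-(3-methylbut-2-en-1-yl)-6-(triisopropylsilyloxy)benzaldehyde | COc1cc(O[Si](C(C)C)(C(C)C)C(C)C)c(C=O)c(O)c1CC=C(C)C
A3 | alternative 1 | 4-(triisopropylsilyloxy)styrene | C=Cc1ccc(O[Si](C(C)C)(C(C)C)C(C)C)cc1
A4 | alternative 2 | (2S)-4'-O-(tert-butyldimethylsilyl) Mundulea flavanone B | COc1cc(O)c2c(c1CC=C(C)C)O[C@H](c1ccc(O[Si](C)(C)C(C)(C)C)cc1)CC2=O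
A5 | alternative 2 | (2S)-5-bromo-2-[4-(tert-butyldimethylsilyloxy)phenyl]-2,3-dihydro-4H-pyran-4-one | BrC1=CO[C@H](c2ccc(O[Si](C)(C)C(C)(C)C)cc2)CC1=O
A6 | alternative 2 | [(1,3-dimethoxy-7-methylocta-1,3,6-trien-1-yl)oxy]trimethylsilane | COC(=CC(OC)=CCC=C(C)C)O[Si](C)(C)C
A7 | alternative 3 | (2S)-5,4'-bis-O-(tert-butyldimethylsilyl) Mundulea flavanone B | COc1cc(O[Si](C)(C)C(C)(C)C)c2c(c1CC=C(C)C)O[C@H](c1ccc(O[Si](C)(C)C(C)(C)C)cc1)CC2=O
A8 | alternative 3 | 2-diazo-1-[6-(tert-butyldimethylsilyloxy)-2-{[4-(tert-butyldimethylsilyloxy)benzyl]oxy}-4-methoxy-3-(3-methylbut-2-en-1-yl)phenyl]ethanone | COc1cc(O[Si](C)(C)C(C)(C)C)c(C(=O)C=[N+]=[N-])c(OCc2ccc(O[Si](C)(C)C(C)(C)C)cc2)c1CC=C(C)C
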